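**Plan**

- Retrosynthesis: the C8–CH2 bond is cut first (Negishi coupling), which separates an (S)-lavandulyl zinc reagent from an 8-iodoflavanone. The pyranone ring is then cut at O1–C8a and C4–C4a together, giving a ring A aryne and an (S)-β-silyloxy ester that already holds O1–C2–C3–C4 and the C2 stereocentre.
- Enabling feature: O1 and the C4 carbonyl stand on the adjacent ring A carbons C8a and C4a, and the C5 methoxy group sits beside C4a. A 3-methoxyaryne (C4a≡C8a) therefore takes an alkoxide at the remote carbon C8a and places the carbanion on C4a, six atoms from the ester carbonyl.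
- Forward order: ring A is made from 5-bromovanillin as a silylaryl triflate; ring B with C2 is made from 2'-hydroxyacetophenone; the aryne annulation closes ring C; C8 iodination, Negishi coupling and MOM removal finish the route.
- Stereochemistry: C2 (S) comes from a ruthenium-catalysed asymmetric transfer hydrogenation and is carried through the annulation with its C–O bond intact. The side-chain centre comes from an Evans dienolate prenylation and is carried into the zinc reagent.

Key step: step 9

Remark on the chemistry: CH2OH, CH2I and CH2ZnI outrank the isopropenyl group whereas CH2Ar does not, so the (2R) side chain of the target has the spatial arrangement of (S)-lavandulol; the descriptors below follow from this.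

**Route**

Step 1
Reactants: 1 3-bromo-4-hydroxy-5-methoxybenzaldehyde (5-bromovanillin)
Product: 3 2-bromo-6-methoxybenzene-1,4-diol, via formate ester 2 (not isolated)
Conditions: H2O2 (30% aq.), NaOH (aq.), THF, 0 °C → rt; then aq. HCl, Na2S2O4 wash
Reagents that add atoms: hydrogen peroxide (OO)
Why: Dakin oxidation, in which hydroperoxide adds to the aldehyde para to the phenoxide, the electron-rich aryl group migrates to oxygen (Baeyer–Villiger type) and formate 2 is saponified in the flask, so that the CHO carbon is replaced by the future C7 oxygen.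

Step 2
Reactants: 3 2-bromo-6-methoxybenzene-1,4-diol
Product: 4 2-bromo-6-methoxy-1,4-bis(trimethylsilyloxy)benzene
Conditions: (Me3Si)2NH, THF, 70 °C; concentrate
Reagents that add atoms: hexamethyldisilazane (C[Si](C)(C)N[Si](C)(C)C)
Why: exhaustive O-silylation with hexamethyldisilazane should put a SiMe3 group on the hindered oxygen flanked by Br and OMe, where the next step needs it, with ammonia as the only by-product.

Step 3
Reactants: 4 2-bromo-6-methoxy-1,4-bis(trimethylsilyloxy)benzene
Product: 8 4-hydroxy-2-methoxy-6-(trimethylsilyl)phenyl trifluoromethanesulfonate, via aryllithium 5 (not isolated), via lithium phenoxide 6 (not isolated), via silyl ether triflate 7 (not isolated)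
Conditions: n-BuLi, THF, −78 °C; Tf2O, −78 → 0 °C; then 1 M HCl, THF, 0 °C
Reagents that add atoms: trifluoromethanesulfonic anhydride (O=S(=O)(C(F)(F)F)OS(=O)(=O)C(F)(F)F)
Why: bromine–lithium exchange gives 5, which takes the SiMe3 group from the neighbouring oxygen (1,3 O→C silyl shift, retro-Brook rearrangement) to give 6, O-triflation gives 7, and the remote aryl O–SiMe3 ether is hydrolysed on acidic work-up, so only the hydroxyl ortho to bromine becomes the triflate and no selective protection is needed.

Step 4
Reactants: 8 4-hydroxy-2-methoxy-6-(trimethylsilyl)phenyl trifluoromethanesulfonate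
Product: 9 2-methoxy-4-(methoxymethoxy)-6-(trimethylsilyl)phenyl trifluoromethanesulfonate
Conditions: MOMCl, iPr2NEt, CH2Cl2, 0 °C → rt
Reagents that add atoms: chloromethyl methyl ether (COCCl)
Why: standard MOM etherification of the free phenol (the future 7-OH) under amine base should leave the aryl triflate and the C–SiMe3 bond untouched and gives a fluoride-stable ether.

Step 5
Reactants: 10 1-(2-hydroxyphenyl)ethan-1-one (2'-hydroxyacetophenone)
Product: 11 1-[2-(methoxymethoxy)phenyl]ethan-1-one
Conditions: MOMCl, iPr2NEt, CH2Cl2, 0 °C → reflux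
Reagents that add atoms: chloromethyl methyl ether (COCCl)
Why: MOM etherification of the chelated phenol removes the acidic O–H before the enolate and aryne steps.

Step 6
Reactants: 11 1-[2-(methoxymethoxy)phenyl]ethan-1-one
Product: 12 methyl 3-[2-(methoxymethoxy)phenyl]-3-oxopropanoate
Conditions: NaH, (MeO)2CO, THF, reflux; then aq. HCl, 0 °C
Reagents that add atoms: dimethyl carbonate (COC(=O)OC)
Why: crossed Claisen condensation, in which the methyl ketone is C-acylated by dimethyl carbonate and the equilibrium is drawn forward by deprotonation of the β-keto ester.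

Step 7
Reactants: 12 methyl 3-[2-(methoxymethoxy)phenyl]-3-oxopropanoate
Product: 13 methyl (3S)-3-hydroxy-3-[2-(methoxymethoxy)phenyl]propanoate
Conditions: RuCl[(S,S)-TsDPEN](p-cymene) (1 mol %), HCO2H/Et3N (5:2), CH2Cl2, 30 °C
Reagents that add atoms: none
Why: Noyori asymmetric transfer hydrogenation of an aryl ketone, for which the (S,S)-TsDPEN ruthenium hydride reduces in the sense acetophenone → (S)-1-phenylethanol and should therefore set the future C2 as (S), while the near-neutral formate medium spares the MOM ether.

Step 8
Reactants: 13 methyl (3S)-3-hydroxy-3-[2-(methoxymethoxy)phenyl]propanoate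
Product: 14 methyl (3S)-3-[2-(methoxymethoxy)phenyl]-3-(trimethylsilyloxy)propanoate
Conditions: Me3SiCl, imidazole, CH2Cl2, 0 °C
Reagents that add atoms: chlorotrimethylsilane (C[Si](C)(C)Cl)
Why: silylation of the secondary alcohol gives a proton-free alkoxide precursor that fluoride can unmask in the key step.

Step 9
Reactants: 9 2-methoxy-4-(methoxymethoxy)-6-(trimethylsilyl)phenyl trifluoromethanesulfonate; 14 methyl (3S)-3-[2-(methoxymethoxy)phenyl]-3-(trimethylsilyloxy)propanoate
Product: 18 (2S)-5-methoxy-7-(methoxymethoxy)-2-[2-(methoxymethoxy)phenyl]-2,3-dihydro-4H-chromen-4-one, via cesium alkoxide 15 (not isolated), via aryne 16 (not isolated), via arylcesium adduct 17 (not isolated)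
Conditions: CsF (3 equiv), 18-crown-6 (0.3 equiv), THF, 0 °C → rt, slow addition of 9 (1.3 equiv); then aq. NH4Cl
Reagents that add atoms: none
Why: Proposed new method: fluoride strips the O–SiMe3 group of 14 to the alkoxide 15 and the C–SiMe3 group of 9 to aryne 16 (loss of triflate); 15 adds through oxygen to the aryne carbon remote from the methoxy group (the future C8a), and the resulting carbanion 17 at C4a attacks the ester carbonyl six atoms away and expels methoxide, so that O1–C8a and C4–C4a form in one operation. The closest known reaction type is the fluoride-mediated annulation of arynes with salicylate esters to xanthones (phenoxide addition, then intramolecular acyl substitution), together with aryne insertion into carboxylic acid C–O bonds; new here are an aliphatic secondary alkoxide released from its silyl ether as the nucleophile and an unactivated aliphatic ester as the acceptor. Ring C is closed by 6-exo-trig attack of the C4a carbanion on the ester C=O after the intermolecular C–O bond formation. No new stereocentre is formed: C2 comes in from 14 and its C–O bond is never broken, so the (S) configuration should be retained as long as the product is not left with base long enough for retro-oxa-Michael opening. The step needs regioselectivity on the aryne and acylation instead of protonation of the carbanion; the first is secured by the C5 methoxy group, whose inductive effect and the attendant aryne distortion direct nucleophiles to the distal carbon and stabilise the carbanion ortho to oxygen, the second by the absence of any O–H (silyl ether, THF in place of acetonitrile) and by the intramolecular six-membered acyl transfer. Methoxide that is released should be consumed at silicon (it frees further aryne from 9 or alkoxide from 14), which keeps the medium from becoming strongly basic.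

Step 10
Reactants: 18 (2S)-5-methoxy-7-(methoxymethoxy)-2-[2-(methoxymethoxy)phenyl]-2,3-dihydro-4H-chromen-4-one
Product: 19 (2S)-8-iodo-5-methoxy-7-(methoxymethoxy)-2-[2-(methoxymethoxy)phenyl]-2,3-dihydro-4H-chromen-4-one
Conditions: NIS (1.05 equiv), CF3CO2H (10 mol %), MeCN, 0 °C → rt
Reagents that add atoms: N-iodosuccinimide (O=C1CCC(=O)N1I)
Why: electrophilic aromatic iodination of the trioxygenated ring A, where C8 should be preferred over C6 because C6 is shielded by the in-plane methyl of the C5 methoxy group (which cannot turn toward the peri carbonyl), as is usual for 5-O-alkyl-7-alkoxy flavonoids, while ring B is far less activated.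

Step 11
Reactants: 20 (4S)-4-benzyl-1,3-oxazolidin-2-one; 21 3-methylbut-2-enoyl chloride
Product: 22 (4S)-4-benzyl-3-(3-methylbut-2-enoyl)-1,3-oxazolidin-2-one
Conditions: n-BuLi, THF, −78 °C; then 21, −78 → 0 °C
Reagents that add atoms: none
Why: N-acylation of the Evans auxiliary by the acid chloride after deprotonation with n-BuLi.

Step 12
Reactants: 22 (4S)-4-benzyl-3-(3-methylbut-2-enoyl)-1,3-oxazolidin-2-one; 23 1-bromo-3-methylbut-2-ene (prenyl bromide)
Product: 25 (4S)-4-benzyl-3-[(2S)-5-methyl-2-(prop-1-en-2-yl)hex-4-enoyl]-1,3-oxazolidin-2-one, via sodium dienolate 24 (not isolated)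
Conditions: NaN(SiMe3)2, THF, −78 °C; then 23, −78 → −40 °C
Reagents that add atoms: none
Why: Evans asymmetric alkylation through dienolate 24, in which γ-deprotonation of the s-cis enoyl imide gives the chelated Z(O)-dienolate that is alkylated at the α-carbon (kinetic site, with deconjugation) on the face opposite the benzyl group, in the sense that turns the propionyl imide into the (R)-2-methylpent-4-enoyl imide and here should give (2S).

Step 13
Reactants: 25 (4S)-4-benzyl-3-[(2S)-5-methyl-2-(prop-1-en-2-yl)hex-4-enoyl]-1,3-oxazolidin-2-one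
Product: 26 (2S)-5-methyl-2-(prop-1-en-2-yl)hex-4-en-1-ol ((S)-lavandulol)
Conditions: LiBH4, MeOH (1 equiv), Et2O, 0 °C
Reagents that add atoms: none
Why: reductive cleavage of the imide by LiBH4 should give the primary alcohol without touching the α-stereocentre or the alkenes and returns the auxiliary.

Step 14
Reactants: 26 (2S)-5-methyl-2-(prop-1-en-2-yl)hex-4-en-1-ol
Product: 27 (3S)-3-(iodomethyl)-2,6-dimethylhepta-1,5-diene
Conditions: I2, PPh3, imidazole, CH2Cl2, 0 °C → rt
Reagents that add atoms: iodine (II)
Why: Appel-type iodination (SN2 at the primary carbon of the alkoxyphosphonium salt) leaves the β-stereocentre and both alkenes alone.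

Step 15
Reactants: 19 (2S)-8-iodo-5-methoxy-7-(methoxymethoxy)-2-[2-(methoxymethoxy)phenyl]-2,3-dihydro-4H-chromen-4-one; 27 (3S)-3-(iodomethyl)-2,6-dimethylhepta-1,5-diene
Product: 29 (2S)-5-methoxy-7-(methoxymethoxy)-2-[2-(methoxymethoxy)phenyl]-8-[(2R)-5-methyl-2-(prop-1-en-2-yl)hex-4-en-1-yl]-2,3-dihydro-4H-chromen-4-one, via alkylzinc iodide 28 (not isolated)
Conditions: 27, Zn dust (activated by BrCH2CH2Br, Me3SiCl), LiCl, THF, 40 °C; then 19, Pd(OAc)2 (5 mol %), SPhos (10 mol %), THF/NMP, 50 °C
Reagents that add atoms: none
Why: Negishi sp3–sp2 cross-coupling, in which zinc insertion gives the primary alkylzinc 28 whose stereocentre is β to the metal and untouched, and a bulky biarylphosphine palladium catalyst should couple it to the hindered aryl iodide faster than β-hydride elimination, while the ketone, the MOM ethers and the base-sensitive C2 centre tolerate the neutral organozinc.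

Step 16
Reactants: 29 (2S)-5-methoxy-7-(methoxymethoxy)-2-[2-(methoxymethoxy)phenyl]-8-[(2R)-5-methyl-2-(prop-1-en-2-yl)hex-4-en-1-yl]-2,3-dihydro-4H-chromen-4-one
Product: 30 kushenol R, (2S)-7-hydroxy-2-(2-hydroxyphenyl)-5-methoxy-8-[(2R)-5-methyl-2-(prop-1-en-2-yl)hex-4-en-1-yl]-2,3-dihydro-4H-chromen-4-one
Conditions: p-TsOH·H2O (0.2 equiv), MeOH, 40 °C; quench with NaHCO3 at full conversion
Reagents that add atoms: none
Why: acid-catalysed acetal exchange (methanolysis of both MOM ethers) frees the two phenols, and the mild acid is chosen so that the new 7-OH does not add to the lavandulyl alkenes and C2 is not epimerised.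

**Compound list**

1 | 3-bromo-4-hydroxy-5-methoxybenzaldehyde (5-bromovanillin) | O=Cc1cc(Br)c(O)c(OC)c1 | starting material
2 | 3-bromo-4-hydroxy-5-methoxyphenyl formate (formed in the flask) | O=COc1cc(Br)c(O)c(OC)c1 | intermediate
3 | 2-bromo-6-methoxybenzene-1,4-diol | Oc1cc(Br)c(O)c(OC)c1 | intermediate
4 | 2-bromo-6-methoxy-1,4-bis(trimethylsilyloxy)benzene | C[Si](C)(C)Oc1cc(Br)c(O[Si](C)(C)C)c(OC)c1 | intermediate
5 | [3-methoxy-2,5-bis(trimethylsilyloxy)phenyl]lithium (formed in the flask) | [Li]c1cc(O[Si](C)(C)C)cc(OC)c1O[Si](C)(C)C | intermediate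
6 | lithium 2-methoxy-6-(trimethylsilyl)-4-(trimethylsilyloxy)phenolate (formed in the flask) | [Li+].[O-]c1c(OC)cc(O[Si](C)(C)C)cc1[Si](C)(C)C | intermediate
7 | 2-methoxy-6-(trimethylsilyl)-4-(trimethylsilyloxy)phenyl trifluoromethanesulfonate (formed in the flask) | C[Si](C)(C)Oc1cc(OC)c(OS(=O)(=O)C(F)(F)F)c([Si](C)(C)C)c1 | intermediate
8 | 4-hydroxy-2-methoxy-6-(trimethylsilyl)phenyl trifluoromethanesulfonate | Oc1cc(OC)c(OS(=O)(=O)C(F)(F)F)c([Si](C)(C)C)c1 | intermediate
9 | 2-methoxy-4-(methoxymethoxy)-6-(trimethylsilyl)phenyl trifluoromethanesulfonate | COCOc1cc(OC)c(OS(=O)(=O)C(F)(F)F)c([Si](C)(C)C)c1 | intermediate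
10 | 1-(2-hydroxyphenyl)ethan-1-one (2'-hydroxyacetophenone) | CC(=O)c1ccccc1O | starting material
11 | 1-[2-(methoxymethoxy)phenyl]ethan-1-one | CC(=O)c1ccccc1OCOC | intermediate
12 | methyl 3-[2-(methoxymethoxy)phenyl]-3-oxopropanoate | COC(=O)CC(=O)c1ccccc1OCOC | intermediate
13 | methyl (3S)-3-hydroxy-3-[2-(methoxymethoxy)phenyl]propanoate | O[C@H](c1ccccc1OCOC)CC(=O)OC | intermediate
14 | methyl (3S)-3-[2-(methoxymethoxy)phenyl]-3-(trimethylsilyloxy)propanoate | C[Si](C)(C)O[C@H](c1ccccc1OCOC)CC(=O)OC | intermediate
15 | cesium (1S)-3-methoxy-1-[2-(methoxymethoxy)phenyl]-3-oxopropan-1-olate (formed in the flask) | [Cs+].[O-][C@H](c1ccccc1OCOC)CC(=O)OC | intermediate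
16 | 3-methoxy-5-(methoxymethoxy)benzyne (formed in the flask) | COC1=CC(OCOC)=CC#C1 | intermediate
17 | cesium 2-methoxy-6-{(1S)-3-methoxy-1-[2-(methoxymethoxy)phenyl]-3-oxopropoxy}-4-(methoxymethoxy)benzen-1-ide (formed in the flask) | [Cs+].O([C@H](c1ccccc1OCOC)CC(=O)OC)c1cc(OCOC)cc(OC)[c-]1 | intermediate
18 | (2S)-5-methoxy-7-(methoxymethoxy)-2-[2-(methoxymethoxy)phenyl]-2,3-dihydro-4H-chromen-4-one | COCOc1cc(OC)c2c(c1)O[C@H](c1ccccc1OCOC)CC2=O | intermediate
19 | (2S)-8-iodo-5-methoxy-7-(methoxymethoxy)-2-[2-(methoxymethoxy)phenyl]-2,3-dihydro-4H-chromen-4-one | COCOc1cc(OC)c2c(c1I)O[C@H](c1ccccc1OCOC)CC2=O | intermediate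
20 | (4S)-4-benzyl-1,3-oxazolidin-2-one | O=C1N[C@@H](Cc2ccccc2)CO1 | starting material
21 | 3-methylbut-2-enoyl chloride | CC(C)=CC(=O)Cl | starting material
22 | (4S)-4-benzyl-3-(3-methylbut-2-enoyl)-1,3-oxazolidin-2-one | CC(C)=CC(=O)N1[C@@H](Cc2ccccc2)COC1=O | intermediate
23 | 1-bromo-3-methylbut-2-ene (prenyl bromide) | CC(C)=CCBr | starting material
24 | sodium (1Z)-1-[(4S)-4-benzyl-2-oxo-1,3-oxazolidin-3-yl]-3-methylbuta-1,3-dien-1-olate (formed in the flask) | [Na+].[O-]/C(=C\C(C)=C)N1[C@@H](Cc2ccccc2)COC1=O | intermediate
25 | (4S)-4-benzyl-3-[(2S)-5-methyl-2-(prop-1-en-2-yl)hex-4-enoyl]-1,3-oxazolidin-2-one | C=C(C)[C@H](CC=C(C)C)C(=O)N1[C@@H](Cc2ccccc2)COC1=O | intermediate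
26 | (2S)-5-methyl-2-(prop-1-en-2-yl)hex-4-en-1-ol ((S)-lavandulol) | C=C(C)[C@H](CC=C(C)C)CO | intermediate
27 | (3S)-3-(iodomethyl)-2,6-dimethylhepta-1,5-diene | C=C(C)[C@H](CC=C(C)C)CI | intermediate
28 | [(2S)-5-methyl-2-(prop-1-en-2-yl)hex-4-en-1-yl]zinc iodide (formed in the flask) | C=C(C)[C@H](CC=C(C)C)C[Zn]I | intermediate
29 | (2S)-5-methoxy-7-(methoxymethoxy)-2-[2-(methoxymethoxy)phenyl]-8-[(2R)-5-methyl-2-(prop-1-en-2-yl)hex-4-en-1-yl]-2,3-dihydro-4H-chromen-4-one | C=C(C)[C@H](CC=C(C)C)Cc1c(OCOC)cc(OC)c2c1O[C@H](c1ccccc1OCOC)CC2=O | intermediate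
30 | kushenol R, (2S)-7-hydroxy-2-(2-hydroxyphenyl)-5-methoxy-8-[(2R)-5-methyl-2-(prop-1-en-2-yl)hex-4-en-1-yl]-2,3-dihydro-4H-chromen-4-one | C=C(C)[C@H](CC=C(C)C)Cc1c(O)cc(OC)c2c1O[C@H](c1ccccc1O)CC2=O | target

**Step count and risks**

Total step count: 16. Longest linear sequence: 8 steps (steps 1–4, 9, 10, 15, 16 from 5-bromovanillin; the branch from 2'-hydroxyacetophenone through steps 5–8 is equally long).

Steps most likely to fail:

1. Step 9 (proposed new method). The alkoxide may be lost to retro-aldol cleavage or elimination before it meets the aryne, the carbanion may be protonated instead of acylated, or the product may open and racemise under the basic medium. Fallback with known chemistry: the same two bonds are made by aryne insertion into the C–O bond of an α,β-unsaturated carboxylic acid. It sets out from 9. (E)-3-[2-(Methoxymethoxy)phenyl]prop-2-enoic acid F1, made from commercial 2-(methoxymethoxy)benzaldehyde and malonic acid (pyridine, piperidine, Knoevenagel–Doebner), is heated with 9 and CsF in THF at 125 °C. The carboxylate should add to the aryne carbon remote from OMe, the carbanion attack the carboxyl carbon, and the four-membered adduct open to (E)-1-[2-hydroxy-6-methoxy-4-(methoxymethoxy)phenyl]-3-[2-(methoxymethoxy)phenyl]prop-2-en-1-one F2. Oxa-Michael ring closure (NaOAc, EtOH, reflux) then gives the racemic flavanone F3, whose (2S) enantiomer is separated by preparative chromatography on a chiral stationary phase. The fallback comes back to the route at 18.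

2. Step 10. Substitution at C6 or over-iodination may compete with the wanted attack at C8. Fallback: regiocontrol is moved to an open-chain phenol. It sets out from 9, which with F1 gives chalcone F2 as above. F2 is iodinated with NIS ortho to its hydrogen-bonded 2'-hydroxyl, the position that becomes C8, to give (E)-1-[2-hydroxy-3-iodo-6-methoxy-4-(methoxymethoxy)phenyl]-3-[2-(methoxymethoxy)phenyl]prop-2-en-1-one F4. Ring closure (NaOAc, EtOH) gives the racemic 8-iodoflavanone F5, which is resolved on a chiral stationary phase. The fallback comes back to the route at 19.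

3. Step 15. The β-branched alkylzinc may transmetalate slowly onto the di-ortho-oxygenated arylpalladium species, allowing protodeiodination, or the alkylpalladium intermediate may isomerise through β-hydride elimination and reinsertion. Fallback: the preformed organometallic is avoided. It sets out from 19 and 27, which are joined directly by nickel-catalysed reductive cross-electrophile coupling (NiBr2(dme), 4,4'-di-tert-butyl-2,2'-bipyridine, Mn powder, NaI, DMA, 60 °C), and it comes back to the route at 29 without new intermediates.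

Further compounds
F1 | step 9 | (E)-3-[2-(methoxymethoxy)phenyl]prop-2-enoic acid | COCOc1ccccc1/C=C/C(=O)O
F2 | step 9 | (E)-1-[2-hydroxy-6-methoxy-4-(methoxymethoxy)phenyl]-3-[2-(methoxymethoxy)phenyl]prop-2-en-1-one | COCOc1cc(O)c(C(=O)/C=C/c2ccccc2OCOC)c(OC)c1
F3 | step 9 | racemic 5-methoxy-7-(methoxymethoxy)-2-[2-(methoxymethoxy)phenyl]-2,3-dihydro-4H-chromen-4-one | COCOc1cc(OC)c2c(c1)OC(c1ccccc1OCOC)CC2=O
F4 | step 10 | (E)-1-[2-hydroxy-3-iodo-6-methoxy-4-(methoxymethoxy)phenyl]-3-[2-(methoxymethoxy)phenyl]prop-2-en-1-one | COCOc1cc(OC)c(C(=O)/C=C/c2ccccc2OCOC)c(O)c1I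
F5 | step 10 | racemic 8-iodo-5-methoxy-7-(methoxymethoxy)-2-[2-(methoxymethoxy)phenyl]-2,3-dihydro-4H-chromen-4-one | COCOc1cc(OC)c2c(c1I)OC(c1ccccc1OCOC)CC2=O
F0 | step 15 | none | none
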